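- In the blue run, substrate stands at 64.7% after 0.500 d and at 44.2% after 2.50 d, while target reaches 19.2%.

- blue: substrate 0.15 M; fresh partner 2 equiv; coupling partner 1.8 equiv; run made earlier
- flask: substrate 0.10 M; fresh partner 2.00 equiv; coupling partner 1.80 equiv; time 12 d

- blue (time / d: target / %, substrate / %): 0.500: 7.2, 64.7; 1.04: 15.3, 53.0; 1.25: 17.0, 51.0; 2.08: 17.7, 45.8; 2.50: 19.2, 44.2

(scatter of a reading: 1 percentage point)

* the best time, 12 d at the latest, for target
* the amount of target, in percent of the substrate charged, at that time



- I count this flask in working times. In the blue run, the whole fall of substrate seen, divided by its early rate of fall, gives 0.790 d.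
- I assume that substrate falls by meeting a partner, so at equal equivalents the time stretches as the charge thins. At [substrate] = 0.10 M, the working time is 1.19 d.
- I hold two times against each other: this working time and the longest time allowed, 12 d. Their ratio is 10.1 turnovers of the working time, so the limit is far longer than the working time, and I look for the best time well before it.
- The forecast differs: it gives 12 d (range 5 d to 12 d) and 22% (range 15% to 33%), “with the best time late”.
- The flask peaks at 13.7% after 2.78 d, when the coupling partner, the limiting reagent, is down to 8.67% of its charge. That peak comes at 2.34 working times.

    open intermediate → side product (k = 0.0670 h⁻¹)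
    target ⇌ isomer of the product (K = 0.880, k = 0.0130 h⁻¹)
    substrate + coupling partner → open intermediate (k = 0.200 M⁻¹ h⁻¹)
    open intermediate + second intermediate → target (k = 0.630 M⁻¹ h⁻¹)
    coupling partner + fresh partner → second intermediate (k = 0.210 M⁻¹ h⁻¹)

- In a neighbour flask with [substrate] = 0.060 M, the working time is 1.98 d, so the same count puts its peak near 4.63 d, earlier than the limit. That neighbour holds 8.51% target after 12.0 d, against its best of 8.65%.

The readings are simulated for substances that don't exist, and the scatter is random.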